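**Assumption:** the target SMILES carries no stereocentre and no defined axis, so there is no configuration to set; the hindered biaryl axis is left unassigned (racemic if it is configurationally stable).

**Retrosynthetic overview**
1. Target ⇐ its bis(isopropyl ether) by vinylogous-ester hydrolysis; the two anisole rings are bought.
2. Both quinone rings ⇐ one thermal operation on a diene-bridged bis(4-hydroxycyclobutenone): two 4π openings and two 6π closures, then oxidation. The biaryl bond is the central C–C bond of the diene, so no aryl–aryl coupling is used.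
3. Bis(cyclobutenone) ⇐ a 1,4-dilithio-1,3-diene + 2 × 3-isopropoxy-4-methylcyclobutenedione (from diisopropyl squarate and MeLi).
4. Dilithiodiene ⇐ 2,5-disubstituted tellurophene (Te–Li exchange) ⇐ 1,3-diyne + Na2Te ⇐ Glaser–Hay dimerisation ⇐ 2-methoxybenzyl bromide + 1-(trimethylsilyl)propyne.
5. Ring order: tellurophene (temporary, step 3), then both quinone rings together (step 6).

**Route**

Step 1
Reactants: 1 1-(trimethylsilyl)propyne; 2 2-methoxybenzyl bromide
Product: 4 4-(2-methoxyphenyl)-1-(trimethylsilyl)but-1-yne, via lithiated silylpropyne 3 (not isolated)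
Conditions: n-BuLi, THF, −78 → −20 °C; then 2, −78 °C → rt
Reagents that add atoms: none
Why: Propargylic lithiation and SN2 alkylation by the benzylic bromide (propargyl anion alkylation); the silyl group blocks the alkyne terminus and directs attack to the CH2 end.

Step 2
Reactants: 4 4-(2-methoxyphenyl)-1-(trimethylsilyl)but-1-yne (2 equiv)
Product: 6 1,8-bis(2-methoxyphenyl)octa-3,5-diyne, via terminal alkyne 5 (not isolated)
Conditions: K2CO3, MeOH, rt; concentrate; then CuCl (10 mol %), TMEDA, O2 (1 atm), acetone, rt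
Reagents that add atoms: none
Why: Base-catalysed protodesilylation frees the terminal alkyne, and two molecules of it are joined at their terminal carbons by Glaser–Hay oxidative homocoupling to give the symmetrical 1,3-diyne.

Step 3
Reactants: 6 1,8-bis(2-methoxyphenyl)octa-3,5-diyne
Product: 7 2,5-bis[2-(2-methoxyphenyl)ethyl]tellurophene
Conditions: Te, NaBH4, H2O/EtOH, 80 °C (N2); then 6, THF/EtOH, 60 °C
Reagents that add atoms: tellurium, [Te]
Why: Telluride adds as a nucleophile to an outer carbon of the conjugated diyne and the enyne tellurolate closes onto the second alkyne (classical chalcogenophene synthesis from 1,3-diynes), which puts Te on the two chain-bearing carbons.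

Step 4
Reactants: 8 diisopropyl squarate
Product: 10 3-isopropoxy-4-methylcyclobut-3-ene-1,2-dione, via methyl carbinol 9 (not isolated)
Conditions: MeLi, THF, −78 °C; then 12 M HCl, CH2Cl2, rt
Reagents that add atoms: methyllithium, [Li]C
Why: 1,2-Addition of MeLi to one squarate carbonyl, then acid-promoted loss of isopropanol from the vinylogous hemiketal, is the standard squarate route to 3-alkoxy-4-alkylcyclobutenediones.

Step 5
Reactants: 7 2,5-bis[2-(2-methoxyphenyl)ethyl]tellurophene; 10 3-isopropoxy-4-methylcyclobut-3-ene-1,2-dione (2.4 equiv)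
Product: 12 4,4'-[(3Z,5Z)-1,8-bis(2-methoxyphenyl)octa-3,5-diene-3,6-diyl]bis(4-hydroxy-3-isopropoxy-2-methylcyclobut-2-en-1-one), via dilithiodiene 11 (not isolated)
Conditions: n-BuLi (2.05 equiv), THF, −78 °C; cannulate into 10, THF, −78 °C; AcOH quench at −78 °C
Reagents that add atoms: none
Why: Twofold tellurium–lithium exchange of the bis-vinylic telluride opens the ring with retention, and each vinyllithium adds 1,2 to the carbonyl of 10 next to C–OiPr (the other is a deactivated vinylogous ester), the known regiochemistry for organolithium addition to 3-alkoxy-4-alkylcyclobutenediones; the two carbinol centres form as a meso/racemic mixture that step 6 erases.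

Step 6
Reactants: 12 the diene-bridged bis(4-hydroxycyclobutenone)
Product: 14 5,5'-diisopropoxy-3,3'-bis[2-(2-methoxyphenyl)ethyl]-6,6'-dimethyl-2,2'-bi(1,4-benzoquinone), via biaryl bis(hydroquinone) 13 (not isolated)
Conditions: p-xylene (0.01 M), 138 °C, Ar; cool, then Ag2O, rt
Reagents that add atoms: none
Why: Proposed new method: a twofold Moore–Liebeskind ring expansion in one pot, in which each 4-alkenyl-4-hydroxycyclobutenone opens (conrotatory 4π, OH rotating outward) to a dienylketene that closes (6π) onto the diene CH and tautomerises to a hydroquinone, so both carbocycles form together, the former diene C4–C5 bond becomes the biaryl bond and the substitution pattern is fixed by step 5; the closest known reaction is the single thermal ring expansion of 4-alkenyl-4-hydroxycyclobutenones to hydroquinones, and Ag2O then oxidises to the bis-quinone.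

Step 7
Reactants: 14 the bis(isopropoxyquinone)
Product: 15 5,5'-dihydroxy-3,3'-bis[2-(2-methoxyphenyl)ethyl]-6,6'-dimethyl-2,2'-bi(1,4-benzoquinone) (target)
Conditions: 2 M NaOH, MeOH/THF, rt, Ar; then 1 M HCl
Reagents that add atoms: sodium hydroxide, [Na+].[OH-]
Why: The 2-alkoxyquinone is a vinylogous ester and is saponified by hydroxide through addition–elimination at the OiPr-bearing carbon, while the aryl methyl ethers are inert.

**Compound list**
1 | 1-(trimethylsilyl)propyne | CC#C[Si](C)(C)C | starting material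
2 | 2-methoxybenzyl bromide | COc1ccccc1CBr | starting material
3 | 3-(trimethylsilyl)prop-2-ynyllithium | [Li]CC#C[Si](C)(C)C | intermediate
4 | 4-(2-methoxyphenyl)-1-(trimethylsilyl)but-1-yne | COc1ccccc1CCC#C[Si](C)(C)C | intermediate
5 | 4-(2-methoxyphenyl)but-1-yne | COc1ccccc1CCC#C | intermediate
6 | 1,8-bis(2-methoxyphenyl)octa-3,5-diyne | COc1ccccc1CCC#CC#CCCc1ccccc1OC | intermediate
7 | 2,5-bis[2-(2-methoxyphenyl)ethyl]tellurophene | COc1ccccc1CCC1=CC=C(CCc2ccccc2OC)[Te]1 | intermediate
8 | diisopropyl squarate (3,4-diisopropoxycyclobut-3-ene-1,2-dione) | CC(C)OC1=C(OC(C)C)C(=O)C1=O | starting material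
9 | 4-hydroxy-2,3-diisopropoxy-4-methylcyclobut-2-en-1-one (racemic; formed as its lithium alkoxide) | CC(C)OC1=C(OC(C)C)C(C)(O)C1=O | intermediate
10 | 3-isopropoxy-4-methylcyclobut-3-ene-1,2-dione | CC(C)OC1=C(C)C(=O)C1=O | intermediate
11 | (3E,5E)-3,6-dilithio-1,8-bis(2-methoxyphenyl)octa-3,5-diene (each Li cis to the neighbouring vinyl CH) | [Li]/C(CCc1ccccc1OC)=C\C=C(/[Li])CCc1ccccc1OC | intermediate
12 | 4,4'-[(3Z,5Z)-1,8-bis(2-methoxyphenyl)octa-3,5-diene-3,6-diyl]bis(4-hydroxy-3-isopropoxy-2-methylcyclobut-2-en-1-one) (meso/racemic mixture at the two carbinol carbons) | CC(C)OC1=C(C)C(=O)C1(O)/C(CCc1ccccc1OC)=C\C=C(/C1(O)C(OC(C)C)=C(C)C1=O)CCc1ccccc1OC | intermediate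
13 | 4,4'-diisopropoxy-6,6'-bis[2-(2-methoxyphenyl)ethyl]-3,3'-dimethyl-[1,1'-biphenyl]-2,2',5,5'-tetrol | COc1ccccc1CCc1c(O)c(OC(C)C)c(C)c(O)c1-c1c(O)c(C)c(OC(C)C)c(O)c1CCc1ccccc1OC | intermediate
14 | 5,5'-diisopropoxy-3,3'-bis[2-(2-methoxyphenyl)ethyl]-6,6'-dimethyl-2,2'-bi(1,4-benzoquinone) | COc1ccccc1CCC1=C(C2=C(CCc3ccccc3OC)C(=O)C(OC(C)C)=C(C)C2=O)C(=O)C(C)=C(OC(C)C)C1=O | intermediate
15 | 5,5'-dihydroxy-3,3'-bis[2-(2-methoxyphenyl)ethyl]-6,6'-dimethyl-2,2'-bi(1,4-benzoquinone) | COc1ccccc1CCC1=C(C2=C(CCc3ccccc3OC)C(=O)C(O)=C(C)C2=O)C(=O)C(C)=C(O)C1=O | target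

**Total steps:** 7 (step 4 is a one-step branch). **Longest linear sequence:** 6 (steps 1, 2, 3, 5, 6, 7).

**Steps most likely to fail, with fallbacks**

Step 6 is the most exposed step. The second 6π closure must occur at a CH that already carries a fully substituted aryl group pointing into the forming ring, and the free phenols of the first ring can intercept the second ketene. The fallback sets out from 10 and comes back at 13: it builds the ring once on a simple vinyl partner and makes the aryl–aryl bond afterwards. Bought 2-methoxybenzylmagnesium chloride and 2,3-dibromopropene (THF, 0 °C) give 2-bromo-4-(2-methoxyphenyl)but-1-ene F1. Bromine–lithium exchange (t-BuLi, −78 °C) gives [4-(2-methoxyphenyl)but-1-en-2-yl]lithium F2, which adds to 10 to give 4-hydroxy-3-isopropoxy-4-[4-(2-methoxyphenyl)but-1-en-2-yl]-2-methylcyclobut-2-en-1-one F3. Thermolysis (toluene, 110 °C) gives 3-isopropoxy-5-[2-(2-methoxyphenyl)ethyl]-2-methylbenzene-1,4-diol F4, whose only free ring position is the future biaryl carbon. Half of it is oxidised (Ag2O) to 3-isopropoxy-5-[2-(2-methoxyphenyl)ethyl]-2-methyl-1,4-benzoquinone F5. Acid-promoted conjugate addition of F4 to F5 (BF3·OEt2, CH2Cl2, 0 °C) gives 13, which Ag2O takes on to 14 as in step 6.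

Step 5 is the next risk. After the first addition the remaining vinyllithium lies cis to the new cyclobutenone and can attack it intramolecularly through a six-membered transition state, and incomplete exchange would leave mono-adduct. The fallback sets out from 7 and comes back at 13: it opens the tellurophene only once and builds the rings one after the other. One equivalent of n-BuLi (THF, −78 °C) gives (3E,5Z)-6-(butyltellanyl)-3-lithio-1,8-bis(2-methoxyphenyl)octa-3,5-diene F6, which adds to 10 to give 4-[(3Z,5Z)-6-(butyltellanyl)-1,8-bis(2-methoxyphenyl)octa-3,5-dien-3-yl]-4-hydroxy-3-isopropoxy-2-methylcyclobut-2-en-1-one F7. Thermolysis (p-xylene, 138 °C) builds the first ring, 2-[(Z)-2-(butyltellanyl)-4-(2-methoxyphenyl)but-1-enyl]-5-isopropoxy-3-[2-(2-methoxyphenyl)ethyl]-6-methylbenzene-1,4-diol F8. Three equivalents of n-BuLi (two for the phenols, one for Te–Li exchange) give the trilithio species F9, in which the first ring is an inert bis-phenoxide. Addition to 10 and work-up give 4-[(Z)-1-{2,5-dihydroxy-4-isopropoxy-6-[2-(2-methoxyphenyl)ethyl]-3-methylphenyl}-4-(2-methoxyphenyl)but-1-en-2-yl]-4-hydroxy-3-isopropoxy-2-methylcyclobut-2-en-1-one F10, and a second thermolysis closes the second ring to 13.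

Step 3 is the third risk, because a dialkyl-substituted diyne is only a weak acceptor for telluride and may stop at open-chain adducts. The fallback sets out from 4 and comes back at 11: it builds the dilithiodiene without tellurium. Compound 4 is desilylated (K2CO3, MeOH) and 5 is isolated. Syn-bromoboration with B-bromo-9-BBN (CH2Cl2, 0 °C) gives B-[(Z)-2-bromo-4-(2-methoxyphenyl)but-1-enyl]-9-borabicyclo[3.3.1]nonane F11. NaOMe followed by CuBr·SMe2 (THF, 0 °C) transfers the alkenyl group to copper, and the alkenylcopper dimerises with retention to (3Z,5Z)-3,6-dibromo-1,8-bis(2-methoxyphenyl)octa-3,5-diene F12. Twofold bromine–lithium exchange (t-BuLi, 4 equiv, −78 °C) gives 11, which is used as in step 5.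

**Further compounds**
F1 | step 6 | 2-bromo-4-(2-methoxyphenyl)but-1-ene | COc1ccccc1CCC(Br)=C
F2 | step 6 | [4-(2-methoxyphenyl)but-1-en-2-yl]lithium | [Li]C(=C)CCc1ccccc1OC
F3 | step 6 | 4-hydroxy-3-isopropoxy-4-[4-(2-methoxyphenyl)but-1-en-2-yl]-2-methylcyclobut-2-en-1-one (racemic) | CC(C)OC1=C(C)C(=O)C1(O)C(=C)CCc1ccccc1OC
F4 | step 6 | 3-isopropoxy-5-[2-(2-methoxyphenyl)ethyl]-2-methylbenzene-1,4-diol | COc1ccccc1CCc1cc(O)c(C)c(OC(C)C)c1O
F5 | step 6 | 3-isopropoxy-5-[2-(2-methoxyphenyl)ethyl]-2-methyl-1,4-benzoquinone | COc1ccccc1CCC1=CC(=O)C(C)=C(OC(C)C)C1=O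
F6 | step 5 | (3E,5Z)-6-(butyltellanyl)-3-lithio-1,8-bis(2-methoxyphenyl)octa-3,5-diene | [Li]/C(CCc1ccccc1OC)=C\C=C(/[Te]CCCC)CCc1ccccc1OC
F7 | step 5 | 4-[(3Z,5Z)-6-(butyltellanyl)-1,8-bis(2-methoxyphenyl)octa-3,5-dien-3-yl]-4-hydroxy-3-isopropoxy-2-methylcyclobut-2-en-1-one (racemic) | CC(C)OC1=C(C)C(=O)C1(O)/C(CCc1ccccc1OC)=C\C=C(/[Te]CCCC)CCc1ccccc1OC
F8 | step 5 | 2-[(Z)-2-(butyltellanyl)-4-(2-methoxyphenyl)but-1-enyl]-5-isopropoxy-3-[2-(2-methoxyphenyl)ethyl]-6-methylbenzene-1,4-diol | COc1ccccc1CCc1c(O)c(OC(C)C)c(C)c(O)c1/C=C(\[Te]CCCC)CCc1ccccc1OC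
F9 | step 5 | trilithio species from F8 (dilithium bis-phenoxide carrying the (Z)-vinyllithium) | COc1ccccc1CCc1c(O[Li])c(OC(C)C)c(C)c(O[Li])c1/C=C(\[Li])CCc1ccccc1OC
F10 | step 5 | 4-[(Z)-1-{2,5-dihydroxy-4-isopropoxy-6-[2-(2-methoxyphenyl)ethyl]-3-methylphenyl}-4-(2-methoxyphenyl)but-1-en-2-yl]-4-hydroxy-3-isopropoxy-2-methylcyclobut-2-en-1-one (racemic) | COc1ccccc1CCc1c(O)c(OC(C)C)c(C)c(O)c1/C=C(\C1(O)C(OC(C)C)=C(C)C1=O)CCc1ccccc1OC
F11 | step 3 | B-[(Z)-2-bromo-4-(2-methoxyphenyl)but-1-enyl]-9-borabicyclo[3.3.1]nonane | COc1ccccc1CC/C(Br)=C/B1C2CCCC1CCC2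
F12 | step 3 | (3Z,5Z)-3,6-dibromo-1,8-bis(2-methoxyphenyl)octa-3,5-diene | Br/C(CCc1ccccc1OC)=C\C=C(/Br)CCc1ccccc1OC
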